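The tetralin (C1 bearing the guaiacyl ring, C2 the ester CH2 C9', C3 the CH2OH C9, C4 the ring CH2; ring A aromatic, ring B saturated) is opened at C1–C2. The free para-hydroxyl of the C1 aryl ring lets C1 become the exocyclic carbon of a para-quinone methide, and C2, alpha to an aldehyde at C9', attacks it as an enamine. This one step closes ring B and sets C1 and C2 from the C3 centre. The precursor is a diaryl carbinol aldehyde with both phenols free and O9 as its TIPS ether, assembled by Evans alkylation (C3) and aryllithium addition to O-silylvanillin. O7 is meta to C8a, so ring A cannot form a quinone methide.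

Key step: step 12

Remark: 6-bromovanillin is assumed to be purchasable (otherwise two steps from vanillin acetate by bromination and hydrolysis); TBS = tert-butyldimethylsilyl, TIPS = triisopropylsilyl.

Step 1
Reactants: 1 6-bromovanillin (2-bromo-4-hydroxy-5-methoxybenzaldehyde)
Product: 2 2-bromo-4-(TBS-oxy)-5-methoxybenzaldehyde
Conditions: TBSCl, imidazole, DMF, rt
Reagents that add atoms: tert-butyldimethylsilyl chloride, CC(C)(C)[Si](C)(C)Cl
Why: Imidazole-promoted O-silylation of the only hydroxyl gives the aryl silyl ether, the aldehyde and the aryl bromide being inert.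

Step 2
Reactants: 2 2-bromo-4-(TBS-oxy)-5-methoxybenzaldehyde
Product: 3 [2-bromo-4-(TBS-oxy)-5-methoxyphenyl]methanol
Conditions: NaBH4, MeOH/THF, 0 °C
Reagents that add atoms: none
Why: Borohydride reduction of the aryl aldehyde to the benzylic alcohol leaves the aryl bromide and the aryl silyl ether untouched at 0 °C.

Step 3
Reactants: 3 [2-bromo-4-(TBS-oxy)-5-methoxyphenyl]methanol
Product: 4 2-bromo-4-(TBS-oxy)-5-methoxybenzyl bromide
Conditions: CBr4, PPh3, CH2Cl2, 0 °C; used promptly
Reagents that add atoms: carbon tetrabromide, BrC(Br)(Br)Br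
Why: The Appel reaction converts the benzylic alcohol into the bromide under neutral conditions, so no acid is present that could strip the para-silyloxy group.

Step 4
Reactants: 5 4-pentenoic acid; 6 (R)-4-benzyl-2-oxazolidinone
Product: 8 (R)-4-benzyl-3-(pent-4-enoyl)oxazolidin-2-one, via mixed pivalic anhydride 7 (not isolated)
Conditions: PivCl, Et3N, THF, −20 °C; then LiCl, 6, −20 °C to rt
Reagents that add atoms: none
Why: N-Acylation of the oxazolidinone through the mixed pivalic anhydride (LiCl/Et3N protocol) is a standard one-flask entry to Evans imides.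

Step 5
Reactants: 8 (R)-4-benzyl-3-(pent-4-enoyl)oxazolidin-2-one; 4 2-bromo-4-(TBS-oxy)-5-methoxybenzyl bromide
Product: 10 (R)-4-benzyl-3-{(S)-2-[2-bromo-4-(TBS-oxy)-5-methoxybenzyl]pent-4-enoyl}oxazolidin-2-one, via sodium Z-enolate 9 (not isolated)
Conditions: NaN(SiMe3)2, THF, −78 °C; then 4, −78 to −40 °C
Reagents that add atoms: none
Why: In this Evans alkylation the chelated Z-enolate is shielded on one face by the 4-benzyl group of the (R)-auxiliary, so the benzylic bromide enters from the other face and sets the (S) centre that becomes C3 (R) of the tetralin.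

Step 6
Reactants: 10 (R)-4-benzyl-3-{(S)-2-[2-bromo-4-(TBS-oxy)-5-methoxybenzyl]pent-4-enoyl}oxazolidin-2-one
Product: 11 (S)-2-[2-bromo-4-(TBS-oxy)-5-methoxybenzyl]pent-4-en-1-ol
Conditions: LiBH4, MeOH (1 equiv), Et2O, 0 °C
Reagents that add atoms: none
Why: Reductive cleavage of the N-acyl oxazolidinone with LiBH4 gives the primary alcohol (future C9) without touching the aryl bromide, the alkene or the new stereocentre, and returns the auxiliary.

Step 7
Reactants: 11 (S)-2-[2-bromo-4-(TBS-oxy)-5-methoxybenzyl]pent-4-en-1-ol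
Product: 12 {[(S)-2-(2-bromo-4-(TBS-oxy)-5-methoxybenzyl)pent-4-en-1-yl]oxy}triisopropylsilane
Conditions: TIPSCl, imidazole, DMAP (cat.), DMF, rt
Reagents that add atoms: triisopropylsilyl chloride, CC(C)[Si](Cl)(C(C)C)C(C)C
Why: Silylation of the primary alcohol as its TIPS ether gives a group that should outlast both the fluoride later used on the aryl TBS ethers and the acid of the key step.

Step 8
Reactants: 13 vanillin
Product: 14 4-(TBS-oxy)-3-methoxybenzaldehyde
Conditions: TBSCl, imidazole, DMF, rt
Reagents that add atoms: tert-butyldimethylsilyl chloride, CC(C)(C)[Si](C)(C)Cl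
Why: Standard imidazole-promoted silylation of the phenol removes the acidic proton before the organolithium step.

Step 9
Reactants: 12 {[(S)-2-(2-bromo-4-(TBS-oxy)-5-methoxybenzyl)pent-4-en-1-yl]oxy}triisopropylsilane; 14 4-(TBS-oxy)-3-methoxybenzaldehyde
Product: 16 [5-(TBS-oxy)-4-methoxy-2-{(S)-2-[(TIPS-oxy)methyl]pent-4-en-1-yl}phenyl][4-(TBS-oxy)-3-methoxyphenyl]methanol (both carbinol epimers), via aryllithium 15 (not isolated)
Conditions: n-BuLi, THF, −78 °C; then 14, −78 °C; aq. NH4Cl
Reagents that add atoms: none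
Why: Bromine–lithium exchange and 1,2-addition of the aryllithium to the aldehyde form the C1–C8a bond; no acidic proton is present, and the carbinol configuration is irrelevant because both epimers ionise to the same quinone methide.

Step 10
Reactants: 16 diaryl carbinol alkene
Product: 18 (3R)-4-{4-(TBS-oxy)-2-[hydroxy(4-(TBS-oxy)-3-methoxyphenyl)methyl]-5-methoxyphenyl}-3-[(TIPS-oxy)methyl]butanal, via 4,5-diol 17 (not isolated)
Conditions: OsO4 (2 mol%), NaIO4, 2,6-lutidine, dioxane/H2O 3:1, rt
Reagents that add atoms: osmium tetroxide, O=[Os](=O)(=O)=O (oxygen donor, regenerated by sodium periodate, [Na+].[O-]I(=O)(=O)=O)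
Why: Lemieux–Johnson cleavage of the terminal alkene gives the C9' aldehyde; 2,6-lutidine keeps the medium from ionising the carbinol, and with both phenols silylated periodate finds no guaiacol to oxidise.

Step 11
Reactants: 18 bis-TBS carbinol aldehyde
Product: 19 (3R)-4-{4-hydroxy-2-[hydroxy(4-hydroxy-3-methoxyphenyl)methyl]-5-methoxyphenyl}-3-[(TIPS-oxy)methyl]butanal (both carbinol epimers; used at once)
Conditions: TBAF (2.2 equiv), AcOH (2.5 equiv), THF, 0 °C
Reagents that add atoms: none
Why: In this chemoselective desilylation fluoride cleaves aryl silyl ethers far faster than a primary alkyl TIPS ether, and the AcOH buffer protects the enolisable aldehyde and the carbinol from base.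

Step 12
Reactants: 19 diphenol carbinol aldehyde
Product: 22 (1S,2R,3R)-7-hydroxy-1-(4-hydroxy-3-methoxyphenyl)-6-methoxy-3-[(TIPS-oxy)methyl]-1,2,3,4-tetrahydronaphthalene-2-carbaldehyde, via quinone methide aldehyde 20 (not isolated), via quinone methide enamine 21 (not isolated)
Conditions: (R)-α,α-diphenylprolinol trimethylsilyl ether (20 mol%), (PhO)2P(O)OH (30 mol%), CH2Cl2 (0.01 M), 0 °C to rt
Reagents that add atoms: none
Why: The phosphoric acid ionises the carbinol of 19, which is para to the free hydroxyl of the pendant ring and to the C6 methoxy of ring A, and loss of the phenolic proton gives the neutral para-quinone methide 20, while the amine condenses with the aldehyde to the E-enamine 21; C2 of the enamine then adds to the exocyclic carbon C1 (1,6-conjugate addition), the guaiacyl ring rearomatises, and the water set free hydrolyses the iminium ion and returns the catalyst. The closest known reaction type is the diarylprolinol silyl ether catalysed 1,6-addition of aldehydes to para-quinone methides, combined with the acid-promoted formation of quinone methides from para-hydroxybenzylic alcohols in the flask; it is applied here inside one molecule. Ring B closes in the 6-(enolexo)-exo-trig mode. C2 is controlled by the enamine face that the (R)-catalyst leaves open, which is also the face favoured by the C3 centre in a chair with CH2OTIPS equatorial (matched pair), and C1 is controlled by the same chair, in which the guaiacyl ring sits equatorial, so that the 1,2-trans-2,3-trans array should result. The step needs C-alkylation within the molecule to outrun attack of a phenol or of the amine on the unhindered quinone methide, which the six-membered transition state and high dilution secure, and it needs a single site of ionisation, which is given because O7 of ring A is meta to C8a and cannot support a quinone methide at C1. A minor C2 epimer can still equilibrate through the enamine to the all-equatorial aldehyde.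

Step 13
Reactants: 22 tetralin diphenol aldehyde
Product: 23 (1S,2R,3R)-7-(TBS-oxy)-1-[4-(TBS-oxy)-3-methoxyphenyl]-6-methoxy-3-[(TIPS-oxy)methyl]-1,2,3,4-tetrahydronaphthalene-2-carbaldehyde
Conditions: TBSCl (2.5 equiv), imidazole, DMF, 0 °C to rt
Reagents that add atoms: tert-butyldimethylsilyl chloride, CC(C)(C)[Si](C)(C)Cl
Why: Silylation of both phenols while C9' is still an aldehyde ensures that a single hydroxyl will be free for the acylation, and C2 already holds its thermodynamic trans arrangement toward the weak base.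

Step 14
Reactants: 23 bis-TBS tetralin aldehyde
Product: 24 {(1S,2R,3R)-7-(TBS-oxy)-1-[4-(TBS-oxy)-3-methoxyphenyl]-6-methoxy-3-[(TIPS-oxy)methyl]-1,2,3,4-tetrahydronaphthalen-2-yl}methanol
Conditions: NaBH4, MeOH/THF, 0 °C
Reagents that add atoms: none
Why: Borohydride reduction of the aldehyde gives the primary alcohol at C9', no other reducible group being present.

Step 15
Reactants: 25 p-coumaric acid
Product: 27 (E)-3-[4-(TBS-oxy)phenyl]acrylic acid, via silyl ester 26 (not isolated)
Conditions: TBSCl (2.5 equiv), imidazole, DMF, rt; then AcOH/THF/H2O, rt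
Reagents that add atoms: tert-butyldimethylsilyl chloride, CC(C)(C)[Si](C)(C)Cl
Why: Bis-silylation followed by selective hydrolysis of the labile silyl ester in aqueous AcOH leaves the aryl silyl ether and frees the acid.

Step 16
Reactants: 24 tetralin primary alcohol; 27 (E)-3-[4-(TBS-oxy)phenyl]acrylic acid
Product: 28 {(1S,2R,3R)-7-(TBS-oxy)-1-[4-(TBS-oxy)-3-methoxyphenyl]-6-methoxy-3-[(TIPS-oxy)methyl]-1,2,3,4-tetrahydronaphthalen-2-yl}methyl (E)-3-[4-(TBS-oxy)phenyl]acrylate
Conditions: DCC, DMAP (cat.), CH2Cl2, 0 °C to rt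
Reagents that add atoms: none
Why: Steglich esterification joins the only free hydroxyl to the cinnamic acid under neutral conditions that leave the E alkene and all silyl ethers alone.

Step 17
Reactants: 28 fully silylated ester
Product: 29 [(1S,2R,3R)-7-hydroxy-1-(4-hydroxy-3-methoxyphenyl)-3-(hydroxymethyl)-6-methoxy-1,2,3,4-tetrahydronaphthalen-2-yl]methyl (E)-3-(4-hydroxyphenyl)acrylate (target)
Conditions: TBAF, AcOH (1:1, excess), THF, 0 °C to rt
Reagents that add atoms: none
Why: Fluoride-mediated global desilylation removes the three aryl TBS groups and the TIPS ether, and the AcOH buffer keeps the phenols protonated so that the cinnamate should neither cleave nor migrate to the freed O9.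

Compound list
1 | 6-bromovanillin (2-bromo-4-hydroxy-5-methoxybenzaldehyde) | COc1cc(C=O)c(Br)cc1O | starting material
2 | 2-bromo-4-(tert-butyldimethylsilyloxy)-5-methoxybenzaldehyde | COc1cc(C=O)c(Br)cc1O[Si](C)(C)C(C)(C)C | intermediate
3 | [2-bromo-4-(tert-butyldimethylsilyloxy)-5-methoxyphenyl]methanol | COc1cc(CO)c(Br)cc1O[Si](C)(C)C(C)(C)C | intermediate
4 | 2-bromo-4-(tert-butyldimethylsilyloxy)-5-methoxybenzyl bromide | COc1cc(CBr)c(Br)cc1O[Si](C)(C)C(C)(C)C | intermediate
5 | 4-pentenoic acid | C=CCCC(=O)O | starting material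
6 | (R)-4-benzyl-2-oxazolidinone | O=C1N[C@H](Cc2ccccc2)CO1 | starting material
7 | pent-4-enoic pivalic anhydride (not isolated) | C=CCCC(=O)OC(=O)C(C)(C)C | intermediate
8 | (R)-4-benzyl-3-(pent-4-enoyl)oxazolidin-2-one | C=CCCC(=O)N1[C@H](Cc2ccccc2)COC1=O | intermediate
9 | sodium (Z)-enolate of imide 8 (not isolated) | C=CC/C=C(\[O-])N1[C@H](Cc2ccccc2)COC1=O.[Na+] | intermediate
10 | (R)-4-benzyl-3-{(S)-2-[2-bromo-4-(tert-butyldimethylsilyloxy)-5-methoxybenzyl]pent-4-enoyl}oxazolidin-2-one | COc1cc(C[C@@H](C(=O)N2[C@H](Cc3ccccc3)COC2=O)CC=C)c(Br)cc1O[Si](C)(C)C(C)(C)C | intermediate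
11 | (S)-2-[2-bromo-4-(tert-butyldimethylsilyloxy)-5-methoxybenzyl]pent-4-en-1-ol | COc1cc(C[C@@H](CO)CC=C)c(Br)cc1O[Si](C)(C)C(C)(C)C | intermediate
12 | {[(S)-2-(2-bromo-4-(tert-butyldimethylsilyloxy)-5-methoxybenzyl)pent-4-en-1-yl]oxy}triisopropylsilane | COc1cc(C[C@@H](CO[Si](C(C)C)(C(C)C)C(C)C)CC=C)c(Br)cc1O[Si](C)(C)C(C)(C)C | intermediate
13 | vanillin | COc1cc(C=O)ccc1O | starting material
14 | 4-(tert-butyldimethylsilyloxy)-3-methoxybenzaldehyde | COc1cc(C=O)ccc1O[Si](C)(C)C(C)(C)C | intermediate
15 | aryllithium from 12 (lithium in place of bromine; not isolated) | COc1cc(C[C@@H](CO[Si](C(C)C)(C(C)C)C(C)C)CC=C)c([Li])cc1O[Si](C)(C)C(C)(C)C | intermediate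
16 | [5-(tert-butyldimethylsilyloxy)-4-methoxy-2-{(S)-2-[(triisopropylsilyloxy)methyl]pent-4-en-1-yl}phenyl][4-(tert-butyldimethylsilyloxy)-3-methoxyphenyl]methanol, both carbinol epimers | COc1cc(C(O)c2cc(O[Si](C)(C)C(C)(C)C)c(OC)cc2C[C@@H](CO[Si](C(C)C)(C(C)C)C(C)C)CC=C)ccc1O[Si](C)(C)C(C)(C)C | intermediate
17 | 4,5-diol from dihydroxylation of the alkene of 16 (not isolated) | COc1cc(C(O)c2cc(O[Si](C)(C)C(C)(C)C)c(OC)cc2C[C@@H](CO[Si](C(C)C)(C(C)C)C(C)C)CC(O)CO)ccc1O[Si](C)(C)C(C)(C)C | intermediate
18 | (3R)-4-{4-(tert-butyldimethylsilyloxy)-2-[hydroxy(4-(tert-butyldimethylsilyloxy)-3-methoxyphenyl)methyl]-5-methoxyphenyl}-3-[(triisopropylsilyloxy)methyl]butanal | COc1cc(C(O)c2cc(O[Si](C)(C)C(C)(C)C)c(OC)cc2C[C@@H](CO[Si](C(C)C)(C(C)C)C(C)C)CC=O)ccc1O[Si](C)(C)C(C)(C)C | intermediate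
19 | (3R)-4-{4-hydroxy-2-[hydroxy(4-hydroxy-3-methoxyphenyl)methyl]-5-methoxyphenyl}-3-[(triisopropylsilyloxy)methyl]butanal (key-step precursor) | COc1cc(C(O)c2cc(O)c(OC)cc2C[C@@H](CO[Si](C(C)C)(C(C)C)C(C)C)CC=O)ccc1O | intermediate
20 | para-quinone methide aldehyde from 19 (either geometry at the exocyclic alkene; not isolated) | COC1=CC(=Cc2cc(O)c(OC)cc2C[C@@H](CO[Si](C(C)C)(C(C)C)C(C)C)CC=O)C=CC1=O | intermediate
21 | E-enamine of 20 with (R)-α,α-diphenylprolinol trimethylsilyl ether (not isolated) | COC1=CC(=Cc2cc(O)c(OC)cc2C[C@@H](CO[Si](C(C)C)(C(C)C)C(C)C)/C=C/N2CCC[C@@H]2C(O[Si](C)(C)C)(c2ccccc2)c2ccccc2)C=CC1=O | intermediate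
22 | (1S,2R,3R)-7-hydroxy-1-(4-hydroxy-3-methoxyphenyl)-6-methoxy-3-[(triisopropylsilyloxy)methyl]-1,2,3,4-tetrahydronaphthalene-2-carbaldehyde (key-step product) | COc1cc([C@H]2c3cc(O)c(OC)cc3C[C@@H](CO[Si](C(C)C)(C(C)C)C(C)C)[C@@H]2C=O)ccc1O | intermediate
23 | (1S,2R,3R)-7-(tert-butyldimethylsilyloxy)-1-[4-(tert-butyldimethylsilyloxy)-3-methoxyphenyl]-6-methoxy-3-[(triisopropylsilyloxy)methyl]-1,2,3,4-tetrahydronaphthalene-2-carbaldehyde | COc1cc([C@H]2c3cc(O[Si](C)(C)C(C)(C)C)c(OC)cc3C[C@@H](CO[Si](C(C)C)(C(C)C)C(C)C)[C@@H]2C=O)ccc1O[Si](C)(C)C(C)(C)C | intermediate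
24 | {(1S,2R,3R)-7-(tert-butyldimethylsilyloxy)-1-[4-(tert-butyldimethylsilyloxy)-3-methoxyphenyl]-6-methoxy-3-[(triisopropylsilyloxy)methyl]-1,2,3,4-tetrahydronaphthalen-2-yl}methanol | COc1cc([C@H]2c3cc(O[Si](C)(C)C(C)(C)C)c(OC)cc3C[C@@H](CO[Si](C(C)C)(C(C)C)C(C)C)[C@@H]2CO)ccc1O[Si](C)(C)C(C)(C)C | intermediate
25 | p-coumaric acid | O=C(O)/C=C/c1ccc(O)cc1 | starting material
26 | tert-butyldimethylsilyl (E)-3-[4-(tert-butyldimethylsilyloxy)phenyl]acrylate (not isolated) | CC(C)(C)[Si](C)(C)OC(=O)/C=C/c1ccc(O[Si](C)(C)C(C)(C)C)cc1 | intermediate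
27 | (E)-3-[4-(tert-butyldimethylsilyloxy)phenyl]acrylic acid | O=C(O)/C=C/c1ccc(O[Si](C)(C)C(C)(C)C)cc1 | intermediate
28 | {(1S,2R,3R)-7-(tert-butyldimethylsilyloxy)-1-[4-(tert-butyldimethylsilyloxy)-3-methoxyphenyl]-6-methoxy-3-[(triisopropylsilyloxy)methyl]-1,2,3,4-tetrahydronaphthalen-2-yl}methyl (E)-3-[4-(tert-butyldimethylsilyloxy)phenyl]acrylate | COc1cc([C@H]2c3cc(O[Si](C)(C)C(C)(C)C)c(OC)cc3C[C@@H](CO[Si](C(C)C)(C(C)C)C(C)C)[C@@H]2COC(=O)/C=C/c2ccc(O[Si](C)(C)C(C)(C)C)cc2)ccc1O[Si](C)(C)C(C)(C)C | intermediate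
29 | [(1S,2R,3R)-7-hydroxy-1-(4-hydroxy-3-methoxyphenyl)-3-(hydroxymethyl)-6-methoxy-1,2,3,4-tetrahydronaphthalen-2-yl]methyl (E)-3-(4-hydroxyphenyl)acrylate, CNP0403384.1 | COc1cc([C@H]2c3cc(O)c(OC)cc3C[C@@H](CO)[C@@H]2COC(=O)/C=C/c2ccc(O)cc2)ccc1O | target

Total step count: 17. Longest linear sequence: 14 steps (from 1 through steps 1, 2, 3, 5, 6, 7, 9, 10, 11, 12, 13, 14, 16 and 17).

Steps most likely to fail

Step 12. The unhindered quinone methide may oligomerise through intermolecular attack of phenols, the amine catalyst may be captured at C1, or ionisation may be too slow under the buffered acid. The fallback sets out from 18, which still carries both aryl TBS groups, and uses neither a free phenol nor an amine. TMSOTf and Et3N in CH2Cl2 at 0 °C should convert the aldehyde into its trimethylsilyl enol ether and cap the carbinol, giving the bis(trimethylsilyl) compound F1. A catalytic amount of TMSOTf at −78 °C then ionises the benzhydryl silyl ether, and the enol ether closes ring B through the same chair (Mukaiyama-type SN1 alkylation of a silyl enol ether by a diarylmethyl electrophile). Any C2 epimer is corrected with DBU. The fallback comes back to the route at 23, so steps 11 to 13 are bypassed.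

Step 11. Fluoride may induce self-condensation of the enolisable aldehyde, the freed para-hydroxy carbinol may close prematurely and without control, or the TIPS ether may be partly lost. The fallback sets out from 12 and keeps the aldehyde masked until the phenols are free.
- Lemieux–Johnson cleavage (OsO4, NaIO4, 2,6-lutidine) passes through the bromo diol F2 and gives the bromo aldehyde F3.
- HC(OMe)3, PPTS and MeOH give the dimethyl acetal F4.
- Bromine–lithium exchange (n-BuLi, −78 °C) gives the aryllithium F5, and its addition to 14 gives the acetal carbinol F6.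
- TBAF removes both aryl TBS groups with no aldehyde present, giving the diphenol acetal F7.
- The acid of step 12 in wet CH2Cl2 hydrolyses the acetal, so the fallback comes back at 19, formed in the flask and carried straight into step 12.

Step 17. The coumaroyl group may migrate from O9' to the freed O9, the ester may cleave under basic fluoride, or the TIPS ether may be lost only sluggishly. The fallback sets out from 22 and avoids aryl silyl ethers in the endgame.
- NaBH4 gives the diphenol alcohol F8.
- A Mitsunobu esterification (PPh3, DIAD, THF, 0 °C) with unprotected p-coumaric acid 25 should acylate only the primary alcohol, giving the TIPS-protected ester F9. The carboxylic acid is by far the most acidic pronucleophile and only the alcohol is activated.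
- HF·pyridine in THF/pyridine removes the single alkyl silyl group under acidic conditions, and the fallback comes back at 29.

Further compounds
F1 | step 12 | trimethylsilyl enol ether of 18 with the carbinol as its trimethylsilyl ether (E/Z mixture, both carbinol epimers) | COc1cc(C(O[Si](C)(C)C)c2cc(O[Si](C)(C)C(C)(C)C)c(OC)cc2C[C@@H](CO[Si](C(C)C)(C(C)C)C(C)C)C=CO[Si](C)(C)C)ccc1O[Si](C)(C)C(C)(C)C
F2 | step 11 | 4,5-diol from dihydroxylation of the alkene of 12 (not isolated) | COc1cc(C[C@@H](CO[Si](C(C)C)(C(C)C)C(C)C)CC(O)CO)c(Br)cc1O[Si](C)(C)C(C)(C)C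
F3 | step 11 | (R)-4-[2-bromo-4-(tert-butyldimethylsilyloxy)-5-methoxyphenyl]-3-[(triisopropylsilyloxy)methyl]butanal | COc1cc(C[C@@H](CO[Si](C(C)C)(C(C)C)C(C)C)CC=O)c(Br)cc1O[Si](C)(C)C(C)(C)C
F4 | step 11 | dimethyl acetal of F3 | COc1cc(C[C@@H](CO[Si](C(C)C)(C(C)C)C(C)C)CC(OC)OC)c(Br)cc1O[Si](C)(C)C(C)(C)C
F5 | step 11 | aryllithium from F4 (lithium in place of bromine; not isolated) | COc1cc(C[C@@H](CO[Si](C(C)C)(C(C)C)C(C)C)CC(OC)OC)c([Li])cc1O[Si](C)(C)C(C)(C)C
F6 | step 11 | dimethyl acetal of 18 (both carbinol epimers) | COc1cc(C(O)c2cc(O[Si](C)(C)C(C)(C)C)c(OC)cc2C[C@@H](CO[Si](C(C)C)(C(C)C)C(C)C)CC(OC)OC)ccc1O[Si](C)(C)C(C)(C)C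
F7 | step 11 | dimethyl acetal of 19 (both carbinol epimers) | COc1cc(C(O)c2cc(O)c(OC)cc2C[C@@H](CO[Si](C(C)C)(C(C)C)C(C)C)CC(OC)OC)ccc1O
F8 | step 17 | (1S,2R,3R)-2-(hydroxymethyl)-1-(4-hydroxy-3-methoxyphenyl)-6-methoxy-3-[(triisopropylsilyloxy)methyl]-1,2,3,4-tetrahydronaphthalen-7-ol | COc1cc([C@H]2c3cc(O)c(OC)cc3C[C@@H](CO[Si](C(C)C)(C(C)C)C(C)C)[C@@H]2CO)ccc1O
F9 | step 17 | O9-triisopropylsilyl ether of the target 29 | COc1cc([C@H]2c3cc(O)c(OC)cc3C[C@@H](CO[Si](C(C)C)(C(C)C)C(C)C)[C@@H]2COC(=O)/C=C/c2ccc(O)cc2)ccc1O
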